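**Plan**
- Retrosynthesis (tetralin numbering: C1 carries the pendant aryl group, C2 the esterified CH2O group, C3 the free CH2OH group): the coumaroyl ester C–O bond is cut first, then the C1–C2 bond of ring B, then the C1–C8a bond between ring A and the carbinol carbon, then the C2–C3 bond (an allyl group on an acyl oxazolidinone).
- Forward: ring A (from O-benzylvanillin) receives the C4–C3 chain as an arylpropanoyl oxazolidinone; C2 and the future formyl carbon arrive as an allyl group; C1 and the pendant ring arrive by aryllithium addition; the alkene is cut to the aldehyde; ring B closes last; the coumaroyl unit is attached before deprotection.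
- Enabling feature: C1 is doubly benzylic, flanked by the pendant 4-oxygenated aryl ring and by ring A whose C6 methoxy group is para to C8a, so a C1 diarylmethanol ionises readily. C2 is α to the carbon that becomes the C2 CH2O group, so at aldehyde level it is an enamine nucleophile.
- Stereochemistry: C3 comes from an auxiliary-controlled allylation with (S)-4-benzyl-2-oxazolidinone. C1 and C2 are relayed from C3 in the half-chair ring closure, C2 also by equilibration. The E-alkene comes from a Doebner condensation.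

Key step: step 9

Remarks on the chemistry: the diarylmethanol intermediates are carried as mixtures of carbinol epimers, because both ionise to the same cation. O-Benzylvanillin and 4-(benzyloxy)benzaldehyde are taken as purchased materials.

**Step 1**
Reactants: 1 4-(benzyloxy)-3-methoxybenzaldehyde (O-benzylvanillin)
Product: 2 4-(benzyloxy)-2-bromo-5-methoxybenzaldehyde
Conditions: Br2 (1.1 equiv), NaOAc, AcOH, rt
Reagents that add atoms: bromine, BrBr
Why: Electrophilic aromatic bromination is expected para to the methoxy group and ortho to the formyl group, the usual regiochemistry of 4-O-alkylvanillins, which places bromine on the carbon that becomes C8a.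

**Step 2**
Reactants: 2 4-(benzyloxy)-2-bromo-5-methoxybenzaldehyde; 3 Meldrum's acid (2,2-dimethyl-1,3-dioxane-4,6-dione)
Product: 6 3-[4-(benzyloxy)-2-bromo-5-methoxyphenyl]propanoic acid, via arylidene Meldrum's acid 4 (not isolated), via benzylic Meldrum's acid 5 (not isolated)
Conditions: HCO2H–Et3N (5:2), 95–100 °C; aq. HCl work-up
Reagents that add atoms: none
Why: A reductive Knoevenagel condensation (condensation, hydride transfer from formate to the arylidene, then hydrolytic decarboxylation) should give the arylpropanoic acid in one pot, and with no transition metal present the aryl bromide and benzyl ether are not at risk.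

**Step 3**
Reactants: 6 3-[4-(benzyloxy)-2-bromo-5-methoxyphenyl]propanoic acid; 7 (4S)-4-benzyl-1,3-oxazolidin-2-one
Product: 9 (4S)-4-benzyl-3-{3-[4-(benzyloxy)-2-bromo-5-methoxyphenyl]propanoyl}-1,3-oxazolidin-2-one, via mixed pivalic anhydride 8 (not isolated)
Conditions: PivCl, Et3N, THF, −20 °C; then 7, LiCl, −20 °C → rt
Reagents that add atoms: none
Why: N-Acylation of the oxazolidinone through a mixed anhydride with LiCl activation is the standard auxiliary loading, and the nucleophile attacks the unhindered arylpropanoyl carbonyl rather than the pivaloyl one.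

**Step 4**
Reactants: 9 (4S)-4-benzyl-3-{3-[4-(benzyloxy)-2-bromo-5-methoxyphenyl]propanoyl}-1,3-oxazolidin-2-one; 10 allyl bromide
Product: 12 (4S)-4-benzyl-3-[(2S)-2-{[4-(benzyloxy)-2-bromo-5-methoxyphenyl]methyl}pent-4-enoyl]-1,3-oxazolidin-2-one, via sodium Z-enolate 11 (not isolated)
Conditions: NaN(SiMe3)2, THF, −78 °C; 10 (3 equiv), −78 → −40 °C
Reagents that add atoms: none
Why: In this Evans asymmetric alkylation the chelated Z-enolate is allylated on the face away from the C4 benzyl group of the (S)-auxiliary, which sets the (2S) centre that becomes C3 (R) of the tetralin.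

**Step 5**
Reactants: 12 (4S)-4-benzyl-3-[(2S)-2-{[4-(benzyloxy)-2-bromo-5-methoxyphenyl]methyl}pent-4-enoyl]-1,3-oxazolidin-2-one
Product: 13 (2S)-2-{[4-(benzyloxy)-2-bromo-5-methoxyphenyl]methyl}pent-4-en-1-ol
Conditions: LiBH4, MeOH (1.5 equiv), THF, 0 °C → rt
Reagents that add atoms: none
Why: Reductive cleavage of the N-acyloxazolidinone with LiBH4 should give the primary alcohol and the recovered auxiliary without epimerising the α-centre or touching the aryl bromide and the alkene.

**Step 6**
Reactants: 13 (2S)-2-{[4-(benzyloxy)-2-bromo-5-methoxyphenyl]methyl}pent-4-en-1-ol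
Product: 14 {[(2S)-2-{[4-(benzyloxy)-2-bromo-5-methoxyphenyl]methyl}pent-4-en-1-yl]oxy}(tert-butyl)dimethylsilane
Conditions: TBSCl, imidazole, DMF, rt
Reagents that add atoms: tert-butyldimethylsilyl chloride (TBSCl), CC(C)(C)[Si](C)(C)Cl
Why: Standard silylation of a primary alcohol masks the future C3 hydroxymethyl group so that it stays distinct from the C2 carbon through the organolithium, oxidative and acidic steps.

**Step 7**
Reactants: 14 {[(2S)-2-{[4-(benzyloxy)-2-bromo-5-methoxyphenyl]methyl}pent-4-en-1-yl]oxy}(tert-butyl)dimethylsilane; 1 4-(benzyloxy)-3-methoxybenzaldehyde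
Product: 16 [4-(benzyloxy)-3-methoxyphenyl]{5-(benzyloxy)-2-[(2S)-2-{[(tert-butyldimethylsilyl)oxy]methyl}pent-4-en-1-yl]-4-methoxyphenyl}methanol (both carbinol epimers), via aryllithium 15 (not isolated)
Conditions: n-BuLi (1.05 equiv), THF, −78 °C; then 1 (1.2 equiv), −78 → −40 °C; H2O quench
Reagents that add atoms: none
Why: Bromine–lithium exchange is faster than any deprotonation at −78 °C and the aryllithium undergoes 1,2-addition to the non-enolisable aldehyde; the new carbinol centre forms unselectively, which is harmless because ionisation in step 9 erases it.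

**Step 8**
Reactants: 16 [4-(benzyloxy)-3-methoxyphenyl]{5-(benzyloxy)-2-[(2S)-2-{[(tert-butyldimethylsilyl)oxy]methyl}pent-4-en-1-yl]-4-methoxyphenyl}methanol
Product: 18 (3R)-4-{4-(benzyloxy)-2-[[4-(benzyloxy)-3-methoxyphenyl](hydroxy)methyl]-5-methoxyphenyl}-3-{[(tert-butyldimethylsilyl)oxy]methyl}butanal (both carbinol epimers), via vicinal diol 17 (not isolated)
Conditions: OsO4 (2 mol %), NaIO4 (4 equiv), 2,6-lutidine, dioxane–H2O (3:1), rt
Reagents that add atoms: sodium periodate NaIO4, [Na+].[O-]I(=O)(=O)=O (terminal oxidant; the aldehyde oxygen is delivered by way of catalytic OsO4, O=[Os](=O)(=O)=O)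
Why: Lemieux–Johnson cleavage (dihydroxylation, then periodate glycol fission) should turn the terminal alkene into the aldehyde, with lutidine keeping the medium from becoming acidic so that the ionisable carbinol survives.

**Step 9**
Reactants: 18 (3R)-4-{4-(benzyloxy)-2-[[4-(benzyloxy)-3-methoxyphenyl](hydroxy)methyl]-5-methoxyphenyl}-3-{[(tert-butyldimethylsilyl)oxy]methyl}butanal
Product: 22 (1S,2R,3R)-7-(benzyloxy)-1-[4-(benzyloxy)-3-methoxyphenyl]-3-{[(tert-butyldimethylsilyl)oxy]methyl}-6-methoxy-1,2,3,4-tetrahydronaphthalene-2-carbaldehyde, via pyrrolidine enamine 19 (not isolated), via diarylmethyl cation 20 (not isolated), via cyclised iminium ion 21 (not isolated)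
Conditions: pyrrolidine (30 mol %), CF3CO2H (60 mol %), CH2Cl2 (0.02 M), 0 °C → rt, stirred until C2 has equilibrated; NaHCO3 quench
Reagents that add atoms: none
Why: Pyrrolidinium trifluoroacetate converts the aldehyde into E-enamine 19 while the excess acid ionises either carbinol epimer to the planar diarylmethyl cation 20, stabilised by the para-benzyloxy group of the pendant ring and by the C6 methoxy group para to C8a; the enamine carbon C2 then bonds to C1 and hydrolysis of iminium ion 21 returns the amine. The closest known reaction is the amine-catalysed SN1-type α-alkylation of aldehydes with diarylmethanols, used here intramolecularly. Ring B closes in a 6-exo-trig mode at the cation (counted in its quinoid form, with the C1=C bond to the pendant ring outside the new ring) and enamine-exo at the nucleophile, through a half-chair. C3, set in step 4, controls both new centres: with its CH2OTBS group pseudo-equatorial the aryl group at C1 should take the pseudo-equatorial site cis to it (1S), and C2 should end trans to both neighbours (2R) through the E-enamine geometry and, being α to the formyl group, through amine-mediated equilibration to the all-equatorial isomer. The step needs C–C bond formation to outrun capture of the cation by amine, water or a second molecule: acid in excess over amine keeps free amine scarce, capture by water is reversible, C1 has no β-hydrogen so elimination is impossible, and high dilution favours ring closure. Sub-stoichiometric acid in dry CH2Cl2 should leave the primary TBS ether and the benzyl ethers in place.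

**Step 10**
Reactants: 22 (1S,2R,3R)-7-(benzyloxy)-1-[4-(benzyloxy)-3-methoxyphenyl]-3-{[(tert-butyldimethylsilyl)oxy]methyl}-6-methoxy-1,2,3,4-tetrahydronaphthalene-2-carbaldehyde
Product: 23 [(1S,2R,3R)-7-(benzyloxy)-1-[4-(benzyloxy)-3-methoxyphenyl]-3-{[(tert-butyldimethylsilyl)oxy]methyl}-6-methoxy-1,2,3,4-tetrahydronaphthalen-2-yl]methanol
Conditions: NaBH4, MeOH–THF, 0 °C
Reagents that add atoms: none
Why: Chemoselective borohydride reduction of the aldehyde gives the C2 hydroxymethyl group and locks the C2 configuration, since the cold reduction is faster than α-epimerisation and the all-trans isomer is the stable one in any case.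

**Step 11**
Reactants: 24 4-(benzyloxy)benzaldehyde; 25 malonic acid
Product: 27 (E)-3-[4-(benzyloxy)phenyl]prop-2-enoic acid, via arylidenemalonic acid 26 (not isolated)
Conditions: pyridine, piperidine (cat.), 100 °C; aq. HCl work-up
Reagents that add atoms: none
Why: The Knoevenagel–Doebner condensation with decarboxylation gives the cinnamic acid, the E geometry following from thermodynamic control in the decarboxylative step.

**Step 12**
Reactants: 23 [(1S,2R,3R)-7-(benzyloxy)-1-[4-(benzyloxy)-3-methoxyphenyl]-3-{[(tert-butyldimethylsilyl)oxy]methyl}-6-methoxy-1,2,3,4-tetrahydronaphthalen-2-yl]methanol; 27 (E)-3-[4-(benzyloxy)phenyl]prop-2-enoic acid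
Product: 28 [(1S,2R,3R)-7-(benzyloxy)-1-[4-(benzyloxy)-3-methoxyphenyl]-3-{[(tert-butyldimethylsilyl)oxy]methyl}-6-methoxy-1,2,3,4-tetrahydronaphthalen-2-yl]methyl (E)-3-[4-(benzyloxy)phenyl]prop-2-enoate
Conditions: DCC, DMAP (cat.), CH2Cl2, 0 °C → rt
Reagents that add atoms: none
Why: Steglich esterification through the N-acylpyridinium ion acylates the only free hydroxyl group, the primary C2 CH2OH, without disturbing the E-alkene.

**Step 13**
Reactants: 28 [(1S,2R,3R)-7-(benzyloxy)-1-[4-(benzyloxy)-3-methoxyphenyl]-3-{[(tert-butyldimethylsilyl)oxy]methyl}-6-methoxy-1,2,3,4-tetrahydronaphthalen-2-yl]methyl (E)-3-[4-(benzyloxy)phenyl]prop-2-enoate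
Product: 29 [(1S,2R,3R)-7-(benzyloxy)-1-[4-(benzyloxy)-3-methoxyphenyl]-3-(hydroxymethyl)-6-methoxy-1,2,3,4-tetrahydronaphthalen-2-yl]methyl (E)-3-[4-(benzyloxy)phenyl]prop-2-enoate
Conditions: HF·pyridine, pyridine–THF, 0 °C → rt
Reagents that add atoms: none
Why: Fluoride-driven desilylation of the primary TBS ether under buffered, mildly acidic conditions should free the C3 hydroxymethyl group without base-promoted migration of the coumaroyl group to it and without touching the benzyl ethers.

**Step 14**
Reactants: 29 [(1S,2R,3R)-7-(benzyloxy)-1-[4-(benzyloxy)-3-methoxyphenyl]-3-(hydroxymethyl)-6-methoxy-1,2,3,4-tetrahydronaphthalen-2-yl]methyl (E)-3-[4-(benzyloxy)phenyl]prop-2-enoate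
Product: 30 [(1S,2R,3R)-7-hydroxy-1-(4-hydroxy-3-methoxyphenyl)-3-(hydroxymethyl)-6-methoxy-1,2,3,4-tetrahydronaphthalen-2-yl]methyl (E)-3-(4-hydroxyphenyl)prop-2-enoate (target)
Conditions: BCl3 (6 equiv), pentamethylbenzene (10 equiv), CH2Cl2, −78 °C; MeOH quench at −78 °C
Reagents that add atoms: none
Why: Lewis-acid debenzylation of the three aryl benzyl ethers with pentamethylbenzene as a non-basic benzyl cation scavenger runs at −78 °C, where the aryl methyl ethers, the E-enoate ester and the primary alcohol (held as a borate until the methanol quench) should persist.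

**Compound list**
1 | 4-(benzyloxy)-3-methoxybenzaldehyde (O-benzylvanillin) | COc1cc(C=O)ccc1OCc1ccccc1 | starting material
2 | 4-(benzyloxy)-2-bromo-5-methoxybenzaldehyde | COc1cc(C=O)c(Br)cc1OCc1ccccc1 | intermediate
3 | Meldrum's acid (2,2-dimethyl-1,3-dioxane-4,6-dione) | CC1(C)OC(=O)CC(=O)O1 | starting material
4 | 5-{[4-(benzyloxy)-2-bromo-5-methoxyphenyl]methylidene}-2,2-dimethyl-1,3-dioxane-4,6-dione | COc1cc(C=C2C(=O)OC(C)(C)OC2=O)c(Br)cc1OCc1ccccc1 | intermediate (not isolated)
5 | 5-{[4-(benzyloxy)-2-bromo-5-methoxyphenyl]methyl}-2,2-dimethyl-1,3-dioxane-4,6-dione | COc1cc(CC2C(=O)OC(C)(C)OC2=O)c(Br)cc1OCc1ccccc1 | intermediate (not isolated)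
6 | 3-[4-(benzyloxy)-2-bromo-5-methoxyphenyl]propanoic acid | COc1cc(CCC(=O)O)c(Br)cc1OCc1ccccc1 | intermediate
7 | (4S)-4-benzyl-1,3-oxazolidin-2-one | O=C1N[C@@H](Cc2ccccc2)CO1 | starting material
8 | 3-[4-(benzyloxy)-2-bromo-5-methoxyphenyl]propanoic 2,2-dimethylpropanoic anhydride | COc1cc(CCC(=O)OC(=O)C(C)(C)C)c(Br)cc1OCc1ccccc1 | intermediate (not isolated)
9 | (4S)-4-benzyl-3-{3-[4-(benzyloxy)-2-bromo-5-methoxyphenyl]propanoyl}-1,3-oxazolidin-2-one | COc1cc(CCC(=O)N2[C@@H](Cc3ccccc3)COC2=O)c(Br)cc1OCc1ccccc1 | intermediate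
10 | allyl bromide (3-bromoprop-1-ene) | C=CCBr | starting material
11 | sodium (Z)-enolate of 9 | COc1cc(C/C=C(\[O-])N2[C@@H](Cc3ccccc3)COC2=O)c(Br)cc1OCc1ccccc1.[Na+] | intermediate (not isolated)
12 | (4S)-4-benzyl-3-[(2S)-2-{[4-(benzyloxy)-2-bromo-5-methoxyphenyl]methyl}pent-4-enoyl]-1,3-oxazolidin-2-one | C=CC[C@H](C(=O)N1[C@@H](Cc2ccccc2)COC1=O)Cc1cc(OC)c(OCc2ccccc2)cc1Br | intermediate
13 | (2S)-2-{[4-(benzyloxy)-2-bromo-5-methoxyphenyl]methyl}pent-4-en-1-ol | C=CC[C@H](CO)Cc1cc(OC)c(OCc2ccccc2)cc1Br | intermediate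
14 | {[(2S)-2-{[4-(benzyloxy)-2-bromo-5-methoxyphenyl]methyl}pent-4-en-1-yl]oxy}(tert-butyl)dimethylsilane | C=CC[C@H](CO[Si](C)(C)C(C)(C)C)Cc1cc(OC)c(OCc2ccccc2)cc1Br | intermediate
15 | aryllithium from 14 (lithium in place of bromine) | C=CC[C@H](CO[Si](C)(C)C(C)(C)C)Cc1cc(OC)c(OCc2ccccc2)cc1[Li] | intermediate (not isolated)
16 | [4-(benzyloxy)-3-methoxyphenyl]{5-(benzyloxy)-2-[(2S)-2-{[(tert-butyldimethylsilyl)oxy]methyl}pent-4-en-1-yl]-4-methoxyphenyl}methanol, both carbinol epimers | C=CC[C@H](CO[Si](C)(C)C(C)(C)C)Cc1cc(OC)c(OCc2ccccc2)cc1C(O)c1ccc(OCc2ccccc2)c(OC)c1 | intermediate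
17 | 1,2-diol from dihydroxylation of the alkene of 16 (epimers at the new secondary alcohol and at the carbinol) | OCC(O)C[C@H](CO[Si](C)(C)C(C)(C)C)Cc1cc(OC)c(OCc2ccccc2)cc1C(O)c1ccc(OCc2ccccc2)c(OC)c1 | intermediate (not isolated)
18 | (3R)-4-{4-(benzyloxy)-2-[[4-(benzyloxy)-3-methoxyphenyl](hydroxy)methyl]-5-methoxyphenyl}-3-{[(tert-butyldimethylsilyl)oxy]methyl}butanal, both carbinol epimers | O=CC[C@H](CO[Si](C)(C)C(C)(C)C)Cc1cc(OC)c(OCc2ccccc2)cc1C(O)c1ccc(OCc2ccccc2)c(OC)c1 | intermediate (key-step precursor)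
19 | (E)-pyrrolidine enamine of 18 | C1CCN(C1)/C=C/[C@H](CO[Si](C)(C)C(C)(C)C)Cc1cc(OC)c(OCc2ccccc2)cc1C(O)c1ccc(OCc2ccccc2)c(OC)c1 | intermediate (not isolated)
20 | diarylmethyl cation of enamine 19, trifluoroacetate | C1CCN(C1)/C=C/[C@H](CO[Si](C)(C)C(C)(C)C)Cc1cc(OC)c(OCc2ccccc2)cc1[CH+]c1ccc(OCc2ccccc2)c(OC)c1.[O-]C(=O)C(F)(F)F | intermediate (not isolated)
21 | cyclised pyrrolidinium (iminium) ion of 22, trifluoroacetate | COc1cc([C@H]2c3cc(OCc4ccccc4)c(OC)cc3C[C@@H](CO[Si](C)(C)C(C)(C)C)[C@@H]2C=[N+]2CCCC2)ccc1OCc1ccccc1.[O-]C(=O)C(F)(F)F | intermediate (not isolated)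
22 | (1S,2R,3R)-7-(benzyloxy)-1-[4-(benzyloxy)-3-methoxyphenyl]-3-{[(tert-butyldimethylsilyl)oxy]methyl}-6-methoxy-1,2,3,4-tetrahydronaphthalene-2-carbaldehyde | COc1cc([C@H]2c3cc(OCc4ccccc4)c(OC)cc3C[C@@H](CO[Si](C)(C)C(C)(C)C)[C@@H]2C=O)ccc1OCc1ccccc1 | intermediate (key-step product)
23 | [(1S,2R,3R)-7-(benzyloxy)-1-[4-(benzyloxy)-3-methoxyphenyl]-3-{[(tert-butyldimethylsilyl)oxy]methyl}-6-methoxy-1,2,3,4-tetrahydronaphthalen-2-yl]methanol | COc1cc([C@H]2c3cc(OCc4ccccc4)c(OC)cc3C[C@@H](CO[Si](C)(C)C(C)(C)C)[C@@H]2CO)ccc1OCc1ccccc1 | intermediate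
24 | 4-(benzyloxy)benzaldehyde | O=Cc1ccc(OCc2ccccc2)cc1 | starting material
25 | malonic acid | OC(=O)CC(=O)O | starting material
26 | 2-{[4-(benzyloxy)phenyl]methylidene}propanedioic acid | OC(=O)C(=Cc1ccc(OCc2ccccc2)cc1)C(=O)O | intermediate (not isolated)
27 | (E)-3-[4-(benzyloxy)phenyl]prop-2-enoic acid | OC(=O)/C=C/c1ccc(OCc2ccccc2)cc1 | intermediate
28 | [(1S,2R,3R)-7-(benzyloxy)-1-[4-(benzyloxy)-3-methoxyphenyl]-3-{[(tert-butyldimethylsilyl)oxy]methyl}-6-methoxy-1,2,3,4-tetrahydronaphthalen-2-yl]methyl (E)-3-[4-(benzyloxy)phenyl]prop-2-enoate | COc1cc([C@H]2c3cc(OCc4ccccc4)c(OC)cc3C[C@@H](CO[Si](C)(C)C(C)(C)C)[C@@H]2COC(=O)/C=C/c2ccc(OCc3ccccc3)cc2)ccc1OCc1ccccc1 | intermediate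
29 | [(1S,2R,3R)-7-(benzyloxy)-1-[4-(benzyloxy)-3-methoxyphenyl]-3-(hydroxymethyl)-6-methoxy-1,2,3,4-tetrahydronaphthalen-2-yl]methyl (E)-3-[4-(benzyloxy)phenyl]prop-2-enoate | COc1cc([C@H]2c3cc(OCc4ccccc4)c(OC)cc3C[C@@H](CO)[C@@H]2COC(=O)/C=C/c2ccc(OCc3ccccc3)cc2)ccc1OCc1ccccc1 | intermediate
30 | [(1S,2R,3R)-7-hydroxy-1-(4-hydroxy-3-methoxyphenyl)-3-(hydroxymethyl)-6-methoxy-1,2,3,4-tetrahydronaphthalen-2-yl]methyl (E)-3-(4-hydroxyphenyl)prop-2-enoate | COc1cc([C@H]2c3cc(O)c(OC)cc3C[C@@H](CO)[C@@H]2COC(=O)/C=C/c2ccc(O)cc2)ccc1O | target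

**Count**
Total steps: 14. Longest linear sequence: 13 steps (steps 1–10 and 12–14, from 1 to 30); step 11 is a one-step side branch.

**Steps most likely to fail**

1. Step 9. The cation may be captured by the amine, by water or by a second molecule (ether formation, oligomerisation) faster than the dilute enamine closes the ring. The ring may also close with the C1 aryl group pseudo-axial, that is, with poor facial selectivity at C1. The fallback sets out from 18 and returns at 22, and uses a stoichiometric enol silane with a Lewis acid in place of amine catalysis. Both the formyl group and the carbinol of 18 are silylated (Me3SiOTf, Et3N, CH2Cl2, 0 °C) to the trimethylsilyl enol ether–trimethylsilyl carbinol ether F1. BF3·OEt2 or catalytic Me3SiOTf in CH2Cl2 at −78 °C then ionises the benzhydryl silyl ether and the enol silane attacks C1 (Mukaiyama-type SN1 alkylation of a silyl enol ether by a benzhydryl cation, which is known chemistry). No amine or water competes, and the low temperature should sharpen the C1 facial preference. A short DBU treatment equilibrates C2 if needed and gives 22.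

2. Step 14. Removing three benzyl groups with a Lewis acid may also cleave a methyl ether next to a freed phenol, benzylate the electron-rich rings, or cause ester migration or cleavage during the acidic quench. The fallback sets out from 23 and returns at 30, and takes the benzyl groups off before the alkene is present. Hydrogenolysis of 23 (H2, Pd/C, EtOAc–EtOH) gives the silyl-protected diphenol alcohol F2. Its primary alcohol is esterified chemoselectively with unprotected p-coumaric acid, OC(=O)/C=C/c1ccc(O)cc1, under Mitsunobu conditions (PPh3, DIAD, THF, 0 °C → rt), where the carboxylic acid and not a phenol is the pronucleophile, to give the silyl-protected target F3. HF·pyridine then gives 30.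

3. Step 8. The electron-rich diarylmethanol may be over-oxidised or ionised under the osmium/periodate conditions, and the hydroxy aldehyde may self-condense on isolation. The fallback sets out from 14 and returns at 18; it cuts the alkene before the carbinol exists and unveils the aldehyde by alcohol oxidation. Lemieux–Johnson cleavage of the robust bromide 14 gives the bromo aldehyde F4, and NaBH4 reduces it to the bromo alcohol F5. Two equivalents of n-BuLi (alkoxide formation, then bromine–lithium exchange; THF, −78 °C) followed by 1 give the diol F6. TEMPO (cat.) with PhI(OAc)2 in CH2Cl2 then oxidises only the primary alcohol and returns 18.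

**Further compounds**
F1 | step 9 | trimethylsilyl enol ether of 18 with the carbinol as its trimethylsilyl ether (enol ether E/Z and carbinol epimers) | C[Si](C)(C)OC=C[C@H](CO[Si](C)(C)C(C)(C)C)Cc1cc(OC)c(OCc2ccccc2)cc1C(O[Si](C)(C)C)c1ccc(OCc2ccccc2)c(OC)c1
F2 | step 14 | (1S,2R,3R)-3-{[(tert-butyldimethylsilyl)oxy]methyl}-1-(4-hydroxy-3-methoxyphenyl)-2-(hydroxymethyl)-6-methoxy-1,2,3,4-tetrahydronaphthalen-7-ol | COc1cc([C@H]2c3cc(O)c(OC)cc3C[C@@H](CO[Si](C)(C)C(C)(C)C)[C@@H]2CO)ccc1O
F3 | step 14 | [(1S,2R,3R)-3-{[(tert-butyldimethylsilyl)oxy]methyl}-7-hydroxy-1-(4-hydroxy-3-methoxyphenyl)-6-methoxy-1,2,3,4-tetrahydronaphthalen-2-yl]methyl (E)-3-(4-hydroxyphenyl)prop-2-enoate | COc1cc([C@H]2c3cc(O)c(OC)cc3C[C@@H](CO[Si](C)(C)C(C)(C)C)[C@@H]2COC(=O)/C=C/c2ccc(O)cc2)ccc1O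
F4 | step 8 | (3R)-4-[4-(benzyloxy)-2-bromo-5-methoxyphenyl]-3-{[(tert-butyldimethylsilyl)oxy]methyl}butanal | O=CC[C@H](CO[Si](C)(C)C(C)(C)C)Cc1cc(OC)c(OCc2ccccc2)cc1Br
F5 | step 8 | (3R)-4-[4-(benzyloxy)-2-bromo-5-methoxyphenyl]-3-{[(tert-butyldimethylsilyl)oxy]methyl}butan-1-ol | OCC[C@H](CO[Si](C)(C)C(C)(C)C)Cc1cc(OC)c(OCc2ccccc2)cc1Br
F6 | step 8 | (3R)-4-{4-(benzyloxy)-2-[[4-(benzyloxy)-3-methoxyphenyl](hydroxy)methyl]-5-methoxyphenyl}-3-{[(tert-butyldimethylsilyl)oxy]methyl}butan-1-ol (carbinol epimers) | OCC[C@H](CO[Si](C)(C)C(C)(C)C)Cc1cc(OC)c(OCc2ccccc2)cc1C(O)c1ccc(OCc2ccccc2)c(OC)c1
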